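**Late time.** Time has nearly stopped paying in the maple run by its last readings: between 8.00 d and 10.0 d that run's product goes from 1.9% to 1.8%, with a scatter of 0.3 percentage points on each reading.

| flask | solid substrate | remark | time |
|---|---|---|---|
| alder | 0.034 M | run made earlier |  |
| maple | 0.075 M | run made earlier |  |
| flask | 0.050 M |  | 15 d |

| run | time / d | solid substrate / % | product / % |
|---|---|---|---|
| alder | 0.625 | 95.6 | 0 |
| alder | 1.67 | 90.5 | 0.5 |
| alder | 3.00 | 87.6 | 1.7 |
| alder | 5.00 | 83.9 | 2.9 |
| alder | 6.00 | 83.6 | 3.7 |
| alder | 10.0 | 81.9 | 4.2 |
| maple | 1.67 | 95.6 | 0.5 |
| maple | 3.00 | 93.9 | 1.2 |
| maple | 5.00 | 92.5 | 1.3 |
| maple | 6.00 | 92.6 | 1.7 |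
| maple | 8.00 | 91.2 | 1.9 |
| maple | 10.0 | 91.3 | 1.8 |

(each reading ± 0.3 percentage points)

- a species is counted by the solid substrate in it: one product counts as two
- at the start none of the solid substrate is in solution
- what has only dissolved of solid substrate counts as not reacted
- starting material means what is dissolved; the solid is not counted in it
- a reading or a percentage of product counts all its forms, free or not

- part of the solid substrate that has turned into other species by 15 d (what has only dissolved does not count)
- product at 15 d, in percent of the solid substrate charged
- starting material at 15 d, in percent of the solid substrate charged
- amount of product if the flask were left three thousand times as long, in percent of the solid substrate charged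

**Your hunch.** You asked for a quick number and guessed that a run's percentages carry over to the new flask, but the alder run ends at 4.2% of product and the maple run, with its heavier charge, at 1.8%, so the percentages fall as the charge rises. As concentrations, counted by the solid substrate in the product, the two last readings meet at 1.43 mM and 1.35 mM, with solid substrate still present in both runs (81.9% and 91.3%).

**Our number.** So we freeze their mean, a reading that we call the product ceiling and take for an equilibrium plateau reached in concentration and not in percent, at 1.39 mM. Dividing it by the flask's charge of 0.050 M, which lies between the two runs, gives 2.78% of product, and conversion the same.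

**The forecast.** The forecast, holding that “the product stops at a fixed concentration”, stands a little above ours: product 3%, conversion 3%, starting material 10.2%, and 3.1% of product if left far longer.

**The result.** The flask gives product 3.07%, conversion 3.07%, starting material 10.1%, and 3.12% of product after the far longer wait.

    crystals ⇌ product, rate k1*(cs1 - [product]) while solid is left; crystals form when [product] > cs1 (solubility = 25.0 mM, k = 0.610 /h)
    solid substrate ⇌ starting material, rate k2*(cs2 - [starting material]) while solid is left; crystals form when [starting material] > cs2 (solubility = 5.10 mM, k = 0.0230 /h)
    2 starting material ⇌ product (K = 30.0 /M, k = 1.30 /M/h)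

**Lighter charge.** We use the ceiling again on a neighbour flask charged with 0.013 M of solid substrate, all else held: 1.39 mM divided by that charge gives 10.7% of product. The neighbour flask gives 11.8%, which is 1.53 mM counted by the solid substrate in the product, beside 1.53 mM counted the same way in the asked flask. At 15.0 d the neighbour flask still holds 49.2% of its charge as solid substrate, beside 39.0% as starting material.

The runs stem from a simulated flask with made-up constants, and the scatter is random.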